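The ten-membered ring is cut across C5–C10 (C1 is the ester-bearing ring carbon, C10 the ring carbon carrying exocyclic C11). The saturated arc C5–C10, which holds both stereocentres C6 and C7, is then a cyclohexane, and the unsaturated arc C1–C4 splits into a vinyl group (C4=C3) on C5 and a 2-(methoxycarbonyl)vinyl group (C1=C2) on the carbinol carbon C10. A single anionic oxy-Cope shift of this trans-1,2-dialkenylcyclohexanol forms C2–C3, cleaves C5–C10 and delivers the ten-membered β-keto ester with the ketone at C10 and the ester at C1; alkene relay and enol acetylation complete the target.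

Key step: step 11

Remark: locants C1–C11 are those of the target ring; C5 and C10 become trigonal in step 11, so of the stereocentres made on the way only C6 and C7 reach the target, and the single enantiomer of the enone is secured by resolution in step 1.

Step 1
Reactants: 1 rac-3,4-dimethylcyclohex-2-en-1-one
Product: 2 (R)-3,4-dimethylcyclohex-2-en-1-one
Conditions: preparative chiral SFC, amylose tris(3,5-dimethylphenylcarbamate) phase, CO2/MeOH
Reagents that add atoms: none
Why: Chromatographic resolution on a chiral stationary phase supplies the single enantiomer whose C4 stereocentre becomes C7 of the target, with no bond made or broken.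

Step 2
Reactants: 3 3-bromofuran; 4 oxirane
Product: 6 2-(furan-3-yl)ethan-1-ol, via furan-3-yllithium 5 (not isolated)
Conditions: n-BuLi, THF, −78 °C; oxirane, BF3·OEt2, −78 °C; H2O
Reagents that add atoms: none
Why: Bromine–lithium exchange at −78 °C (cold enough to stop lithium migrating to the furan 2-position) followed by BF3-assisted epoxide opening gives the two-carbon homologated alcohol.

Step 3
Reactants: 6 2-(furan-3-yl)ethan-1-ol
Product: 7 3-(2-bromoethyl)furan
Conditions: CBr4, PPh3, CH2Cl2, 0 °C
Reagents that add atoms: carbon tetrabromide, BrC(Br)(Br)Br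
Why: Appel reaction, a neutral SN2 bromination that the acid-sensitive furan tolerates.

Step 4
Reactants: 7 3-(2-bromoethyl)furan; 2 (R)-3,4-dimethylcyclohex-2-en-1-one
Product: 9 {[(3S,4R)-3-[2-(furan-3-yl)ethyl]-3,4-dimethylcyclohex-1-en-1-yl]oxy}trimethylsilane, via Grignard reagent 8 (not isolated)
Conditions: Mg, THF, rt; then 2, CuBr·SMe2 (10 mol %), TMSCl, DMPU, THF, −78 → −40 °C; Et3N, pentane, cold aq. NaHCO3
Reagents that add atoms: chlorotrimethylsilane, C[Si](C)(C)Cl
Why: Copper-catalysed, TMSCl-accelerated conjugate addition of the Grignard reagent (Kharasch-type 1,4-addition) delivers the furylethyl group to the β-carbon anti to the adjacent pseudoaxial methyl, which sets the quaternary stereocentre C6 with the two methyls cis by substrate control, and the enolate is captured regiospecifically as the C10–C5 silyl enol ether.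

Step 5
Reactants: 10 benzeneselenenyl chloride; 11 ethyl vinyl ether
Product: 13 (phenylselanyl)acetaldehyde, via chloro ether 12 (not isolated)
Conditions: CH2Cl2, −78 → 0 °C; then H2O, NaHCO3, 0 °C
Reagents that add atoms: water, O
Why: Markovnikov electrophilic selenenylation of the enol ether gives the α-chloro ether, whose hydrolysis unmasks the aldehyde used as vinyl cation equivalent.

Step 6
Reactants: 9 silyl enol ether; 13 (phenylselanyl)acetaldehyde
Product: 15 (2R,3S,4R)-3-[2-(furan-3-yl)ethyl]-2-[1-hydroxy-2-(phenylselanyl)ethyl]-3,4-dimethylcyclohexan-1-one (carbinol epimers), via lithium enolate 14 (not isolated)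
Conditions: MeLi, THF, 0 °C → rt; 13, −78 °C; AcOH, −78 °C
Reagents that add atoms: none
Why: Methyllithium cleaves the silyl enol ether to the regiodefined lithium enolate, which undergoes aldol addition at −78 °C (first half of the Clive–Kowalski α-vinylation), the aldehyde entering C5 on the face opposite the pseudoaxial C6 methyl, that is cis to the furylethyl arm; the carbinol centre is lost in step 7 and C5 is reset in step 8.

Step 7
Reactants: 15 aldol adduct
Product: 17 (2S,3S,4R)-2-ethenyl-3-[2-(furan-3-yl)ethyl]-3,4-dimethylcyclohexan-1-one, via mesylate 16 (not isolated)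
Conditions: MsCl, Et3N, CH2Cl2, 0 °C → rt
Reagents that add atoms: none
Why: Mesylation triggers the Reich-type anti elimination of the β-hydroxy selenide (seleniranium ion, then loss of PhSeCl), which unveils the vinyl group regiospecifically out of conjugation with the ketone and leaves C5 untouched.

Step 8
Reactants: 17 C5-epimeric vinyl ketone
Product: 19 (2R,3S,4R)-2-ethenyl-3-[2-(furan-3-yl)ethyl]-3,4-dimethylcyclohexan-1-one, via potassium dienolate 18 (not isolated)
Conditions: KH, THF, 0 °C → rt; inverse addition to AcOH, THF, −78 °C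
Reagents that add atoms: none
Why: Irreversible deprotonation under equilibrating conditions gives the conjugated, more substituted dienolate, and kinetic α-protonation (deconjugative protonation of a dienolate) delivers the proton axially to C5 from the face opposite the pseudoaxial C6 methyl, so that the vinyl group should end equatorial and trans to the furylethyl arm; C5 is erased in step 11, so any remaining epimer converges there.

Step 9
Reactants: 19 vinyl ketone; 20 ethynylmagnesium bromide
Product: 21 (1S,2R,3S,4R)-2-ethenyl-1-ethynyl-3-[2-(furan-3-yl)ethyl]-3,4-dimethylcyclohexan-1-ol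
Conditions: LaCl3·2LiCl, THF, −78 → 0 °C; H2O
Reagents that add atoms: none
Why: Lanthanum-assisted 1,2-addition of the weakly basic alkynyl Grignard reagent outruns enolisation, and because the axial trajectory at C10 is blocked by the syn-axial C6 methyl the nucleophile enters equatorially, which sets C10 with ethynyl trans to the C5 vinyl group and the hydroxyl axial.

Step 10
Reactants: 21 propargylic alcohol
Product: 22 methyl 2-[(1S,2R,3S,4R)-2-ethenyl-3-[2-(furan-3-yl)ethyl]-1-hydroxy-3,4-dimethylcyclohexyl]prop-2-enoate
Conditions: Pd(OAc)2 (2 mol %), 2-(diphenylphosphino)pyridine, MsOH (less than the phosphine), CO (20 bar), MeOH/CH2Cl2, 45 °C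
Reagents that add atoms: carbon monoxide, [C-]#[O+]; methanol, CO
Why: Palladium-catalysed Markovnikov methoxycarbonylation (hydroesterification) of the terminal alkyne with the pyridylphosphine/acid catalyst places the ester on the internal alkyne carbon and so gives the 2-substituted acrylate directly, the alkyne reacting far faster than the vinyl group and the phosphine buffering the acid so that the tertiary alcohol and the furan survive.

Step 11
Reactants: 22 dialkenylcyclohexanol
Product: 25 methyl (4E,6S,7R)-6-[2-(furan-3-yl)ethyl]-6,7-dimethyl-10-oxocyclodec-4-ene-1-carboxylate (C1 epimers), via potassium alkoxide 23 (not isolated), via potassium enolate 24 (not isolated)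
Conditions: KHMDS, 18-crown-6, THF (0.01 M), −78 → 0 °C; AcOH, −78 °C
Reagents that add atoms: none
Why: KHMDS with 18-crown-6 gives the naked potassium alkoxide 23, whose oxyanion weakens the C5–C10 bond so that a charge-accelerated [3,3]-sigmatropic shift (anionic oxy-Cope rearrangement, the established ring expansion of 1,2-dialkenylcyclohexanols to cyclodec-5-enones) forms C2–C3 and cleaves C5–C10 below room temperature. The ten-membered ring arises by four-carbon ring expansion of the cyclohexane, not by end-to-end cyclisation, so the step is unimolecular and free of the entropic cost of macrocyclisation. No stereocentre is created: C5 and C10 become trigonal, C6 and C7 are spectators, and the chair transition state with vinyl and acrylate trans-diequatorial and the oxide axial fixes the new C4=C5 alkene as E. The [3,3] path must beat β-lactonisation, oxa-Michael oligomerisation and a [1,3]-shift; the gauche diequatorial alkenyl arms, dilution and low temperature favour it, and above all the ester on C1 makes the acrylate the acceptor for the allyl terminus C3 and the product a stabilised β-keto ester enolate 24, so the shift should be fast and irreversible. Cold acetic acid releases 25 with the ketone at C10 and the ester at C1, the two carbons that still need functionalising.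

Step 12
Reactants: 25 β-keto ester
Product: 27 methyl (1(10)Z,4E,6S,7R)-6-[2-(furan-3-yl)ethyl]-6,7-dimethyl-10-[(trifluoromethanesulfonyl)oxy]cyclodeca-1(10),4-diene-1-carboxylate, via sodium enolate 26 (not isolated)
Conditions: NaH, THF, 0 °C; PhNTf2, 0 °C → rt
Reagents that add atoms: N-phenylbis(trifluoromethanesulfonimide), O=S(=O)(N(c1ccccc1)S(=O)(=O)C(F)(F)F)C(F)(F)F
Why: O-Sulfonylation of the chelated sodium enolate of the β-keto ester with the mild triflyl donor (enol triflate formation) gives the Z enol triflate without touching the furan or the C4=C5 alkene.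

Step 13
Reactants: 27 enol triflate
Product: 28 methyl (1(10)Z,4E,6S,7R)-10-formyl-6-[2-(furan-3-yl)ethyl]-6,7-dimethylcyclodeca-1(10),4-diene-1-carboxylate
Conditions: Pd(PPh3)4 (5 mol %), CO (3 bar), Bu3SnH (slow addition), LiCl, THF, 50 °C
Reagents that add atoms: carbon monoxide, [C-]#[O+]
Why: Reductive carbonylation of the vinyl triflate (Stille formylation: oxidative addition to zerovalent palladium, CO insertion, hydride transfer from tin, reductive elimination) installs C11 as the aldehyde with retention of alkene geometry, slow addition of the tin hydride keeping direct reduction of the triflate in check.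

Step 14
Reactants: 28 enal
Product: 31 methyl (1E,3Z,6R,7R)-10-formyl-6-[2-(furan-3-yl)ethyl]-6,7-dimethylcyclodeca-1,3-diene-1-carboxylate (C10 epimers), via potassium dienolate 29 (not isolated), via potassium trienolate 30 (not isolated)
Conditions: KOtBu (0.5 equiv, then 0.7 equiv more), t-BuOH, THF, −20 → 0 °C; inverse addition to AcOH, THF, −78 °C
Reagents that add atoms: none
Why: Base-mediated prototropic relay (γ-deprotonation of the enal, reprotonation, then ester-activated removal of the doubly allylic C3 proton) moves both ring alkenes into the C1–C4 dienoate because the deprotonated material collects in the most delocalised anion, the trienolate 30, free aldehyde left by the first substoichiometric charge of base serving as proton shuttle; cold acid protonates this extended enolate kinetically at the α-carbon C10, and any conjugated enal tautomer formed alongside gives the same trienolate in step 15.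

Step 15
Reactants: 31 aldehyde
Product: 33 methyl (1E,3Z,6R,7R,10Z)-10-[(acetyloxy)methylidene]-6-[2-(furan-3-yl)ethyl]-6,7-dimethylcyclodeca-1,3-diene-1-carboxylate (CNP0318171.1), via lithium trienolate 32 (not isolated)
Conditions: LiHMDS, toluene/THF, −78 → −20 → −78 °C; Ac2O, −78 °C
Reagents that add atoms: acetic anhydride, CC(=O)OC(C)=O
Why: Deprotonation of the α-branched aldehyde gives the lithium trienolate, which is allowed to settle into the chelate in which lithium bridges the enolate oxygen and the C1 ester carbonyl, possible only with oxygen cis to C1, and O-acetylation of this aldehyde enolate then fixes the Z enol acetate of the target.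

Compound list
1 | rac-3,4-dimethylcyclohex-2-en-1-one | CC1CCC(=O)C=C1C | starting material
2 | (R)-3,4-dimethylcyclohex-2-en-1-one | O=C1C=C(C)[C@H](C)CC1 | intermediate
3 | 3-bromofuran | Brc1ccoc1 | starting material
4 | oxirane | C1CO1 | starting material
5 | furan-3-yllithium | [Li]c1ccoc1 | intermediate
6 | 2-(furan-3-yl)ethan-1-ol | OCCc1ccoc1 | intermediate
7 | 3-(2-bromoethyl)furan | BrCCc1ccoc1 | intermediate
8 | [2-(furan-3-yl)ethyl]magnesium bromide | Br[Mg]CCc1ccoc1 | intermediate
9 | {[(3S,4R)-3-[2-(furan-3-yl)ethyl]-3,4-dimethylcyclohex-1-en-1-yl]oxy}trimethylsilane | C[Si](C)(C)OC1=C[C@@](C)(CCc2ccoc2)[C@H](C)CC1 | intermediate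
10 | benzeneselenenyl chloride | Cl[Se]c1ccccc1 | starting material
11 | ethyl vinyl ether | C=COCC | starting material
12 | 1-chloro-1-ethoxy-2-(phenylselanyl)ethane | CCOC(Cl)C[Se]c1ccccc1 | intermediate
13 | (phenylselanyl)acetaldehyde | O=CC[Se]c1ccccc1 | intermediate
14 | lithium (3S,4R)-3-[2-(furan-3-yl)ethyl]-3,4-dimethylcyclohex-1-en-1-olate | [Li]OC1=C[C@@](C)(CCc2ccoc2)[C@H](C)CC1 | intermediate
15 | (2R,3S,4R)-3-[2-(furan-3-yl)ethyl]-2-[1-hydroxy-2-(phenylselanyl)ethyl]-3,4-dimethylcyclohexan-1-one (carbinol epimers) | OC(C[Se]c1ccccc1)[C@H]1[C@@](C)(CCc2ccoc2)[C@H](C)CCC1=O | intermediate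
16 | 1-[(1R,2S,3R)-2-[2-(furan-3-yl)ethyl]-2,3-dimethyl-6-oxocyclohexyl]-2-(phenylselanyl)ethyl methanesulfonate | CS(=O)(=O)OC(C[Se]c1ccccc1)[C@H]1[C@@](C)(CCc2ccoc2)[C@H](C)CCC1=O | intermediate
17 | (2S,3S,4R)-2-ethenyl-3-[2-(furan-3-yl)ethyl]-3,4-dimethylcyclohexan-1-one | C=C[C@H]1[C@@](C)(CCc2ccoc2)[C@H](C)CCC1=O | intermediate
18 | potassium (3S,4R)-2-ethenyl-3-[2-(furan-3-yl)ethyl]-3,4-dimethylcyclohex-1-en-1-olate | [K+].[O-]C1=C(C=C)[C@@](C)(CCc2ccoc2)[C@H](C)CC1 | intermediate
19 | (2R,3S,4R)-2-ethenyl-3-[2-(furan-3-yl)ethyl]-3,4-dimethylcyclohexan-1-one | C=C[C@@H]1[C@@](C)(CCc2ccoc2)[C@H](C)CCC1=O | intermediate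
20 | ethynylmagnesium bromide | C#C[Mg]Br | starting material
21 | (1S,2R,3S,4R)-2-ethenyl-1-ethynyl-3-[2-(furan-3-yl)ethyl]-3,4-dimethylcyclohexan-1-ol | C=C[C@@H]1[C@@](C)(CCc2ccoc2)[C@H](C)CC[C@@]1(O)C#C | intermediate
22 | methyl 2-[(1S,2R,3S,4R)-2-ethenyl-3-[2-(furan-3-yl)ethyl]-1-hydroxy-3,4-dimethylcyclohexyl]prop-2-enoate | C=C[C@@H]1[C@@](C)(CCc2ccoc2)[C@H](C)CC[C@@]1(O)C(=C)C(=O)OC | intermediate
23 | potassium alkoxide of 22 | C=C[C@@H]1[C@@](C)(CCc2ccoc2)[C@H](C)CC[C@@]1([O-])C(=C)C(=O)OC.[K+] | intermediate
24 | potassium enolate of 25 (1(10)E,4E, as formed through the chair) | C1C/C=C/[C@@](C)(CCc2ccoc2)[C@H](C)CC\C([O-])=C1/C(=O)OC.[K+] | intermediate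
25 | methyl (4E,6S,7R)-6-[2-(furan-3-yl)ethyl]-6,7-dimethyl-10-oxocyclodec-4-ene-1-carboxylate (C1 epimers) | COC(=O)C1CC/C=C/[C@@](C)(CCc2ccoc2)[C@H](C)CCC1=O | intermediate
26 | sodium enolate of 25 (chelated, 1(10)Z) | C1C/C=C/[C@@](C)(CCc2ccoc2)[C@H](C)CC/C([O-])=C1/C(=O)OC.[Na+] | intermediate
27 | methyl (1(10)Z,4E,6S,7R)-6-[2-(furan-3-yl)ethyl]-6,7-dimethyl-10-[(trifluoromethanesulfonyl)oxy]cyclodeca-1(10),4-diene-1-carboxylate | C1C/C=C/[C@@](C)(CCc2ccoc2)[C@H](C)CC/C(OS(=O)(=O)C(F)(F)F)=C1/C(=O)OC | intermediate
28 | methyl (1(10)Z,4E,6S,7R)-10-formyl-6-[2-(furan-3-yl)ethyl]-6,7-dimethylcyclodeca-1(10),4-diene-1-carboxylate | C1C/C=C/[C@@](C)(CCc2ccoc2)[C@H](C)CC/C(C=O)=C1/C(=O)OC | intermediate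
29 | potassium dienolate of 28 (C11–O, C10=C11, C1=C2; C4=C5 retained) | COC(=O)C1=CC/C=C/[C@@](C)(CCc2ccoc2)[C@H](C)CCC1=C[O-].[K+] | intermediate
30 | potassium trienolate (C10=C11, C1=C2, C3=C4) | COC(=O)/C1=C/C=C\C[C@@](C)(CCc2ccoc2)[C@H](C)CCC1=C[O-].[K+] | intermediate
31 | methyl (1E,3Z,6R,7R)-10-formyl-6-[2-(furan-3-yl)ethyl]-6,7-dimethylcyclodeca-1,3-diene-1-carboxylate (C10 epimers) | COC(=O)/C1=C/C=C\C[C@@](C)(CCc2ccoc2)[C@H](C)CCC1C=O | intermediate
32 | lithium (Z)-trienolate of 31 | COC(=O)/C1=C/C=C\C[C@@](C)(CCc2ccoc2)[C@H](C)CC\C1=C\O[Li] | intermediate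
33 | methyl (1E,3Z,6R,7R,10Z)-10-[(acetyloxy)methylidene]-6-[2-(furan-3-yl)ethyl]-6,7-dimethylcyclodeca-1,3-diene-1-carboxylate | COC(=O)/C1=C/C=C\C[C@@](C)(CCc2ccoc2)[C@H](C)CC\C1=C\OC(C)=O | target

Total step count: 15 (the resolution included). Longest linear sequence: 13 steps, from 3-bromofuran 3 to 33 through steps 2–4 and 6–15.

Steps most likely to fail

Step 14. The proton relay may stall at the kinetic dienolate, or the free aldehyde may be lost to aldol-type self-condensation, so that the C4=C5 alkene is not moved. The fallback sets out from 28 and masks the aldehyde first. LiHMDS in THF at −78 °C gives the lithium dienolate F3, and acetic anhydride traps it as the skipped dienol acetate F4, which still carries the C4=C5 alkene. This alkene is then walked into conjugation on the neutral substrate with a metal hydride catalyst (RuHCl(CO)(PPh3)3, toluene, 60–80 °C). Because C6 is quaternary, hydride insertion and β-hydride elimination can only run toward C3. The fallback comes back to the route at 33.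

Step 15. The enolate geometry may be poorly controlled, with O-acetylation occurring from the non-chelated enolate and giving the wrong geometry at C10=C11. The fallback sets out from 31 and gives up stereocontrol in the acylation. Thermodynamic acetylation (Ac2O, Et3N, DMAP) is followed by chromatographic separation of 33 from the (10E) enol acetate F5. F5 is returned to the aldehyde by mild methanolysis (K2CO3, MeOH, 0 °C) and re-subjected, so the loop comes back at 31.

Step 11. β-Lactonisation or intermolecular oxa-Michael addition of the tertiary alkoxide may outpace the sigmatropic shift. The fallback sets out from 22 and removes the alkoxide altogether. Silylation (TMSOTf, 2,6-lutidine, CH2Cl2, −78 °C) gives the trimethylsilyl ether F1. Heating in toluene with BHT in a sealed tube (160–180 °C) effects the neutral siloxy-Cope ring expansion to the ten-membered silyl enol ether F2. Hydrolysis (aqueous citric acid, THF) comes back to the route at 25.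

Further compounds
F1 | step 11 | methyl 2-[(1S,2R,3S,4R)-2-ethenyl-3-[2-(furan-3-yl)ethyl]-3,4-dimethyl-1-(trimethylsilyloxy)cyclohexyl]prop-2-enoate | C=C[C@@H]1[C@@](C)(CCc2ccoc2)[C@H](C)CC[C@@]1(O[Si](C)(C)C)C(=C)C(=O)OC
F2 | step 11 | methyl (1(10)E,4E,6S,7R)-6-[2-(furan-3-yl)ethyl]-6,7-dimethyl-10-(trimethylsilyloxy)cyclodeca-1(10),4-diene-1-carboxylate | C1C/C=C/[C@@](C)(CCc2ccoc2)[C@H](C)CC\C(O[Si](C)(C)C)=C1/C(=O)OC
F3 | step 14 | lithium (Z)-dienolate of 28 (C10=C11, C1=C2; C4=C5 retained) | COC(=O)/C1=C/C/C=C/[C@@](C)(CCc2ccoc2)[C@H](C)CC\C1=C\O[Li]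
F4 | step 14 | methyl (1E,4E,6S,7R,10Z)-10-[(acetyloxy)methylidene]-6-[2-(furan-3-yl)ethyl]-6,7-dimethylcyclodeca-1,4-diene-1-carboxylate | COC(=O)/C1=C/C/C=C/[C@@](C)(CCc2ccoc2)[C@H](C)CC\C1=C\OC(C)=O
F5 | step 15 | methyl (1E,3Z,6R,7R,10E)-10-[(acetyloxy)methylidene]-6-[2-(furan-3-yl)ethyl]-6,7-dimethylcyclodeca-1,3-diene-1-carboxylate | COC(=O)/C1=C/C=C\C[C@@](C)(CCc2ccoc2)[C@H](C)CC/C1=C\OC(C)=O
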